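## Structural features

The target (C30H22O17) is a linear chain of five benzene rings, A to E, held together only by four diaryl ether oxygens, which join position 1 of ring A to B1, B2 to C1, C4 to D1 and D2 to E1. There is no biaryl C–C bond, no stereocentre and no hindered axis, so no stereocentres stand next to each other and nothing stereochemical has to be set. Ring A is a 2,4,6-trihydroxyphenyl group, ring B carries hydroxyls at B3 and B5 beside the two ether carbons B1 and B2, ring C is 1,4-dioxygenated with hydroxyls at C3 and C5 flanking C4, ring D is pentaoxygenated (ethers at D1 and D2, hydroxyls at D3 to D5), and ring E is a 3,4,5-trihydroxyphenyl group. The thirteen free phenols are the fragile part: the pyrogallol units of rings D and E and the para-dioxygenated ring C oxidize readily in air, above all under base, so they should stay masked as alkyl ethers until the last step. The real difficulty is the regiocontrolled formation of four ethers between electron-rich rings, each of which has one doubly flanked terminus (position 1 of ring A, B2, C4 and D2), the worst case both for SNAr and for metal-mediated coupling. In addition, the four oxygens of ring B must be told apart. The key step exploits the resorcinol unit of ring B (B3-OH, B4-H, B5-OH) that adjoins the two neighbouring ether carbons B1 and B2: a dioxygenated vinylketene and an alkoxyalkyne deliver exactly this pattern, so the hindered ether between rings A and B can be made by O-alkylation before ring B exists, and each oxygen of ring B appears with a different substituent.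

## Logic of the disconnections

29 ⇒ 28. The thirteen O–alkyl bonds (twelve O–CH3 and the O–CH2CH3 at B5) are cut first, so that the polyphenol is unveiled last. The free phenol is the only oxidation-prone form of the skeleton and should exist for one step only; every earlier intermediate is then a robust ether. The forward step must cleave all alkyl aryl ethers, including the congested central methoxy groups of rings D and E, and leave the four diaryl ethers intact.

28 ⇒ 18 + 27. The bond between the B2 oxygen and C1 is cut. It is the middle ether, so two halves of similar size result, and C1 has two free ortho positions, so all congestion lies on the oxygen side. The forward step must arylate an oxygen flanked by the B1 aryloxy and B3 methoxy groups, and that oxygen must be the only free hydroxyl of 18.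

18 ⇒ 17 ⇒ 16. The O–benzyl bond at B2 is restored and the O–CH3 bond at B3 is cut. These two functional-group steps only exchange the roles of the neighbouring oxygens, but they lead back to 16, the direct product of the ring-forming step. Forward, methylation must be complete before hydrogenolysis, and hydrogenolysis must spare every other ether.

16 ⇒ 10 + 11. Four bonds of ring B are cut: B6–B1, B3–B4, B5–B6 and B2–B3. Ring B falls apart into the four-carbon unit of 10 and the two-carbon unit of 11, the hindered ether between rings A and B becomes an ether on an open chain, and the differentiation of the ring B oxygens is settled by the substituents chosen in 10 and 11. The forward step demands a clean Wolff rearrangement, a regiospecific (2+2) addition of 11, and ring closure onto the benzyloxy-bearing terminus.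

10 ⇒ 8 (through 9). The C=N2 bond is cut back to a methyl group. Diazo transfer onto an activated methyl ketone avoids the acylation of diazomethane with a conjugated acid chloride. The demand is selective enolization, met because the methyl group is the only enolizable position of 8, and a vinylogous ester that tolerates an amide base at low temperature.

8 ⇒ 6 + 7, 6 ⇒ 5 ⇒ 3 + 4. The O–CH2Ph bond is cut, then the enol oxygen is traced to an enamine nitrogen, then the C=C bond between the aryloxy-bearing carbon (future B1) and the one-carbon unit (future B2) is cut. This reduces the enol ether to the simple ketone 3 and the formyl equivalent 4. Forward, 4 must condense at the methylene between carbonyl and aryloxy oxygen rather than at the methyl group, and 7 must alkylate the formyl oxygen of 6.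

3 ⇒ 1 + 2. The O–CH2 bond, the future ether between rings A and B, is cut. The most hindered ether of the left half is thereby made on an sp3 carbon, and the demand is only a Williamson alkylation of the doubly flanked phenol 1 by the reactive halide 2.

27 ⇒ 25 (through 26). The C1–B bond of ring C is cut to C–H. C1–H is the only aromatic C–H of 25 without an ortho substituent, so ring C can enter as the simple iodide 24 without a second handle. The demand is steric site control in the C–H borylation and a mild cleavage of the boronic ester 26.

25 ⇒ 23 + 24. The C4–O bond of ring C is cut, which joins 24 to the ring D–E phenol 23. The forward step is a coupling of a doubly flanked iodide with a singly flanked phenol, which needs a ligand system made for hindered ethers.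

23 ⇒ 21 (through 22) ⇒ 19 + 20. The D1 hydroxyl is traced to a formyl group, and the D2–O bond to ring E is cut. The formyl group serves twice: it activates the neighbouring bromide of 19 for ether formation and then becomes the D1 oxygen. Rings D and E thus come from 19 and 20 with all their oxygens in place. The forward steps demand coupling at a bromide flanked by formyl and methoxy, and aryl rather than hydride migration in the oxidation of 21.

## Other disconnections considered

Alternative 1: The cut removes both ether bonds of ring C at once (O–B2 and O–D1). Ring C becomes 2,6-dimethoxybenzene-1,4-diol A1, and the two halves become the ring A–B fluoroaldehyde A2 (fluorine at B2, formyl at B5) and the ring D–E fluoroaldehyde A3 (fluorine at D1, formyl at D4). In the forward key step, with Cs2CO3 in DMSO, the unflanked phenoxide of A1 would displace fluoride from A2 and the flanked phenoxide would then displace fluoride from A3. Each substitution would be an addition–elimination assisted by the para-formyl group, and the product would be the undecamethyl dialdehyde A4. Two Dakin oxidations of A4 would then turn the formyl groups into the B5 and D4 hydroxyls before ether cleavage.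
- In favour: three fragments and two ether bonds in one operation, no transition metal, no diazo compound, no light, and formyl groups that are both activators and masked hydroxyls.
- Against: the fluorine of A2 lies between a methoxy and a bulky aryloxy group on a donor-rich ring. The formyl group of A3 lies between two methoxy groups and should be twisted out of conjugation. The order of arylation of the two oxygens of A1 rests on sterics alone, and the electron-rich dianion of A1 is prone to air oxidation. A2 and A3 each already contain a hindered ether (the A–B ether and the D–E ether), so the hard bond of the left half is only moved into a fragment synthesis.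
- Comparison: on structure it exploits the para relation of B5 to B2 and of D4 to D1, whereas the chosen plan exploits the resorcinol unit of ring B. On mechanism it is ionic addition–elimination against a pericyclic cascade. It is the better plan in convergence and in operational safety, and equal in the final dealkylation. In step economy it is expected to be comparable or slightly longer, because of the two extra oxidations of A4 and the fragment syntheses.

Alternative 2: The cut opens ring D at D1–D2. Four ring carbons (D2 to D5) would come from dimethyl squarate A5 and two (D6 and D1) from the alkenyllithium A6, which carries ring C on its enol ether oxygen. In the forward sequence A6 would add to a carbonyl group of A5, and methylation of the tertiary alkoxide would give the 4-alkenyl-2,3,4-trimethoxycyclobutenone A7. Heating A7 should cause 4π ring opening and 6π ring closure (Moore-type ring expansion), which forms the D1–D2 bond and gives the phenol A8, free only at D2.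
- In favour: the most oxygenated ring is made with every oxygen placed and D2 alone free, ready for arylation by ring E. The doubly flanked C4–O–D1 ether is formed as a vinyl ether before ring D exists. The rearrangement of A7 is thermal, without diazo compound or ultraviolet light.
- Against: A6 is a β-aryloxy vinyllithium that can lose aryloxide, and its preparation would take several steps. Ring D is available commercially with its oxygens in place (19), so building it costs steps. The ring A–B half would still be needed, and the D2 hydroxyl of A8 is as flanked as the B2 hydroxyl of 18.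
- Comparison: on structure it addresses ring D where the chosen plan addresses ring B. On mechanism the two share the electrocyclic opening and closure and are equal in regiochemical certainty. It is the better plan in that the hydroxyl to be arylated emerges free, whereas the chosen route needs steps 7 and 8 first. It is the weaker plan in step economy for the ring C–D–E half, which the chosen route assembles in four steps from purchased rings.

Alternative 3: The cut opens ring A between its positions 1 and 2, back to the methyl 6-aryloxy-3,5-dioxohexanoate A9, which carries ring B as its aryloxy group. In the forward key step, triple deprotonation of A9 with excess lithium diisopropylamide would let the aryloxy-bearing terminal carbon attack the ester carbonyl (Claisen cyclization), and enolization would give the 2-aryloxyphloroglucinol A10.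
- In favour: the route is biomimetic, the ether between rings A and B is formed by alkylation on an sp3 carbon, and ring A appears directly as the free triol.
- Against: ring A is the simplest ring of the target and can be bought in protected form (1), so making it gains nothing. C-acylation has to compete with O-acylation (lactonization) of the chain of A9. The free triol A10 would have to be re-protected before any copper-mediated coupling. Most importantly, the differentiated ring B (benzyloxy at B2, ethers at B3 and B5) must be made beforehand by other means, which is the very problem the chosen key step solves.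
- Comparison: on structure it builds the least demanding ring. On mechanism it is an anionic condensation against a pericyclic cascade. It is equal to the chosen plan in making the ether between rings A and B by alkylation rather than by aryl coupling. It is expected to be longer overall.

Key step: step 6

Remark on the chemistry: the target is achiral, so the only stereochemical element of the route is the enol ether geometry of 8, 9 and 10 (benzyloxy trans to the carbonyl carbon). Compounds 1, 2, 4, 7, 11, 19, 20 and 24 are taken to be catalogue compounds, 11 as its solution in hexanes.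

Remark on the precursor: the atom mapping of 10 onto 16 is self-consistent (diazo carbon to B6, carbonyl carbon to B3, aryloxy-bearing carbon to B1, benzyloxy-bearing carbon to B2, the carbons of 11 to B4 and B5). Diazo ketone 10 is reached by diazo transfer onto methyl ketone 8 rather than by acylation of diazomethane, which avoids a conjugated acid chloride, hydrogen chloride next to an enol ether, and diazomethane itself.

## Route

Step 1
Reactants: 1 2,4,6-trimethoxyphenol; 2 chloroacetone
Product: 3 1-(2,4,6-trimethoxyphenoxy)propan-2-one
Conditions: K2CO3, KI (cat.), acetone, reflux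
Reagents that add atoms: none
Why: Williamson ether synthesis; the phenoxide of 1, although flanked by two methoxy groups, should be alkylated readily by the reactive α-chloro ketone (iodide catalysis), which forms the future ether between rings A and B on an sp3 carbon and sidesteps any hindered aryl–oxygen coupling.

Step 2
Reactants: 3 1-(2,4,6-trimethoxyphenoxy)propan-2-one; 4 N,N-dimethylformamide dimethyl acetal
Product: 5 (Z)-4-(dimethylamino)-3-(2,4,6-trimethoxyphenoxy)but-3-en-2-one
Conditions: 4 (1.3 equiv), toluene, 100 °C
Reagents that add atoms: none
Why: Enaminone formation by condensation of an amide acetal at the more acidic methylene between carbonyl and aryloxy oxygen, the known site for aryloxyacetones; the dimethylamino group is expected trans to the acetyl group, and a small excess of 4 limits a second condensation at the methyl group.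

Step 3
Reactants: 5 (Z)-4-(dimethylamino)-3-(2,4,6-trimethoxyphenoxy)but-3-en-2-one
Product: 6 (E)-4-hydroxy-3-(2,4,6-trimethoxyphenoxy)but-3-en-2-one
Conditions: 1 M aq. HCl, THF, rt
Reagents that add atoms: water, O
Why: Acid hydrolysis of a vinylogous amide (addition of water to the iminium form, loss of dimethylamine) should release the α-formyl ketone, which rests as its chelated enol; the mild conditions avoid deformylation, and the crude enol is used directly.

Step 4
Reactants: 6 (E)-4-hydroxy-3-(2,4,6-trimethoxyphenoxy)but-3-en-2-one; 7 benzyl bromide
Product: 8 (Z)-4-(benzyloxy)-3-(2,4,6-trimethoxyphenoxy)but-3-en-2-one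
Conditions: K2CO3, DMF, rt
Reagents that add atoms: none
Why: O-Alkylation of the potassium enolate of a 2-substituted 3-oxoaldehyde in a dipolar aprotic solvent is expected at the less hindered formyl oxygen, because C-alkylation would create a quaternary carbon bearing the aryloxy group; the isomer with benzyloxy trans to acetyl should predominate, and a minor isomer would be removed by chromatography.

Step 5
Reactants: 8 (Z)-4-(benzyloxy)-3-(2,4,6-trimethoxyphenoxy)but-3-en-2-one
Product: 10 (Z)-4-(benzyloxy)-1-diazo-3-(2,4,6-trimethoxyphenoxy)but-3-en-2-one, via trifluoroacetyl diketone 9 (not isolated)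
Conditions: LiN(SiMe3)2, THF, −78 °C; CF3CO2CH2CF3; aq. HCl quench; then 4-AcNHC6H4SO2N3, Et3N, H2O (1 equiv), MeCN, rt
Reagents that add atoms: 4-acetamidobenzenesulfonyl azide, CC(=O)Nc1ccc(cc1)S(=O)(=O)N=[N+]=[N-]; 2,2,2-trifluoroethyl trifluoroacetate, FC(F)(F)COC(=O)C(F)(F)F (its trifluoroacetyl group is carried only by 9)
Why: Detrifluoroacetylative diazo transfer, the standard entry to α′-diazo enones; the kinetic lithium enolate of the methyl ketone (the only enolizable position) is C-trifluoroacetylated to 9, and the activated methylene then accepts the diazo group from the sulfonyl azide while the trifluoroacetyl group leaves on the sulfonamide nitrogen. The solid sulfonyl azide is among the safer diazo-transfer reagents, and no diazomethane is needed.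

Step 6
Reactants: 10 (Z)-4-(benzyloxy)-1-diazo-3-(2,4,6-trimethoxyphenoxy)but-3-en-2-one; 11 ethoxyethyne
Product: 16 2-(benzyloxy)-5-ethoxy-3-(2,4,6-trimethoxyphenoxy)phenol, via vinylketene 12 (not isolated), via cyclobutenone 13 (not isolated), via dienylketene 14 (not isolated), via cyclohexadienone 15 (not isolated)
Conditions: hν (254 nm, low-pressure Hg lamps, quartz), 11 (3 equiv), degassed ClCH2CH2Cl, rt; then 80 °C in the dark
Reagents that add atoms: none
Why: This is a Danheiser benzannulation in its photochemical form; the closest known reaction type is the union of α,β-unsaturated α′-diazo ketones with alkoxyalkynes. Light expels N2 from 10 and the alkenyl group shifts to the former diazo carbon (Wolff rearrangement, new B6–B1 bond) to give vinylketene 12, whose oxygen donors sit on the vinyl unit and do not conjugate with the carbonyl π* orbital that the alkyne attacks. The ketene carbonyl carbon bonds to the unsubstituted, nucleophilic carbon of 11 and the ketene α-carbon to the ethoxy-bearing carbon in a (2+2) cycloaddition (B3–B4 and B5–B6 bonds), giving 13. Reversible 4π electrocyclic opening of 13 gives dienylketene 14, and ring B closes by thermal disrotatory 6π electrocyclization of the ketene carbon onto the benzyloxy-bearing terminus (B2–B3 bond), after which 15 tautomerizes to the phenol; the warm second stage converts any 13 that survives irradiation. No stereocentre remains in 16, because the sp3 carbons of 13 and 15 disappear on ring opening and enolization. The selectivity required is regiochemical and is secured by the polarization of the ynol ether, which places ethoxy at B5, meta to the new B3 hydroxyl with B4-H between them. The benzyloxy group trans to the acyl carbon in 10 keeps that oxygen away from the diazo carbon and points it outward in the ring closure, so the four oxygens of ring B emerge as free OH (B3), ethyl ether (B5), benzyl ether (B2) and aryl ether (B1).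

Step 7
Reactants: 16 2-(benzyloxy)-5-ethoxy-3-(2,4,6-trimethoxyphenoxy)phenol
Product: 17 2-(benzyloxy)-5-ethoxy-1-methoxy-3-(2,4,6-trimethoxyphenoxy)benzene
Conditions: MeI, K2CO3, acetone, reflux
Reagents that add atoms: iodomethane, CI
Why: Williamson methylation of the only free phenol; it caps B3 so that B2 can later be the single nucleophilic oxygen.

Step 8
Reactants: 17 2-(benzyloxy)-5-ethoxy-1-methoxy-3-(2,4,6-trimethoxyphenoxy)benzene
Product: 18 4-ethoxy-2-methoxy-6-(2,4,6-trimethoxyphenoxy)phenol
Conditions: H2 (1 atm), Pd/C (10 wt% Pd), EtOAc/EtOH, rt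
Reagents that add atoms: none
Why: Hydrogenolysis of the benzyl aryl ether over palladium should leave methyl, ethyl and diaryl ethers untouched and free the B2 hydroxyl as the only OH group.

Step 9
Reactants: 19 2-bromo-3,4,5-trimethoxybenzaldehyde; 20 3,4,5-trimethoxyphenol
Product: 21 3,4,5-trimethoxy-2-(3,4,5-trimethoxyphenoxy)benzaldehyde
Conditions: CuI (10 mol%), N,N-dimethylglycine hydrochloride (30 mol%), Cs2CO3, dioxane, 100 °C
Reagents that add atoms: none
Why: Ullmann diaryl ether synthesis with a monovalent copper catalyst and an amino acid ligand; the ortho-formyl group activates the flanked bromide and the phenol partner is unhindered and electron-rich, which forms the D2–O–E1 ether.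

Step 10
Reactants: 21 3,4,5-trimethoxy-2-(3,4,5-trimethoxyphenoxy)benzaldehyde
Product: 23 3,4,5-trimethoxy-2-(3,4,5-trimethoxyphenoxy)phenol, via aryl formate 22 (not isolated)
Conditions: mCPBA, CH2Cl2, 0 °C to rt; aq. Na2S2O3; then K2CO3 (cat.), MeOH, rt
Reagents that add atoms: 3-chloroperoxybenzoic acid (mCPBA), OOC(=O)c1cccc(Cl)c1
Why: Dakin-type sequence (Baeyer–Villiger oxidation of an electron-rich benzaldehyde, then methanolysis of the formate); migration of the aryl group rather than hydride is favoured by the ortho aryloxy and para methoxy donors, so the formyl carbon is replaced by the D1 oxygen.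

Step 11
Reactants: 23 3,4,5-trimethoxy-2-(3,4,5-trimethoxyphenoxy)phenol; 24 2-iodo-1,3-dimethoxybenzene
Product: 25 1-(2,6-dimethoxyphenoxy)-3,4,5-trimethoxy-2-(3,4,5-trimethoxyphenoxy)benzene
Conditions: CuI (10 mol%), picolinic acid (20 mol%), K3PO4, DMSO, 90 °C
Reagents that add atoms: none
Why: Copper-catalysed Ullmann coupling under the picolinic acid/K3PO4/DMSO conditions developed for hindered diaryl ethers; the iodide is flanked by two small methoxy groups and the phenol by one aryloxy group, a tri-ortho-substituted case within the reach of this ligand system.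

Step 12
Reactants: 25 1-(2,6-dimethoxyphenoxy)-3,4,5-trimethoxy-2-(3,4,5-trimethoxyphenoxy)benzene
Product: 27 {3,5-dimethoxy-4-[3,4,5-trimethoxy-2-(3,4,5-trimethoxyphenoxy)phenoxy]phenyl}boronic acid, via pinacol boronate 26 (not isolated)
Conditions: [Ir(OMe)(cod)]2 (1.5 mol%), 4,4'-di-tert-butyl-2,2'-bipyridine (3 mol%), B2pin2 (1 equiv), THF, 80 °C; then NaIO4, aq. HCl, THF/H2O, rt
Reagents that add atoms: bis(pinacolato)diboron, CC1(C)OB(OC1(C)C)B1OC(C)(C)C(C)(C)O1; water, O
Why: Sterically controlled iridium-catalysed C–H borylation; C1–H of ring C is the only aromatic hydrogen of 25 without an ortho substituent (D6–H, E2–H and E6–H are flanked on both sides, C2–H and C6–H on one), so boron should enter there alone. Periodate then cleaves the pinacol ester in the same pot to give the free boronic acid needed for the copper coupling.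

Step 13
Reactants: 18 4-ethoxy-2-methoxy-6-(2,4,6-trimethoxyphenoxy)phenol; 27 {3,5-dimethoxy-4-[3,4,5-trimethoxy-2-(3,4,5-trimethoxyphenoxy)phenoxy]phenyl}boronic acid
Product: 28 2-(5-ethoxy-3-methoxy-2-{3,5-dimethoxy-4-[3,4,5-trimethoxy-2-(3,4,5-trimethoxyphenoxy)phenoxy]phenoxy}phenoxy)-1,3,5-trimethoxybenzene
Conditions: Cu(OAc)2 (1 equiv), pyridine (5 equiv), 4 Å MS, CH2Cl2, dry air, rt; 27 in 1.5-fold excess
Reagents that add atoms: none
Why: Chan–Lam oxidative O-arylation, in which air is the terminal oxidant and returns the copper to its divalent acetate; the boron-bearing carbon has two free ortho positions, so the congestion lies only on the phenol oxygen, and 2,6-disubstituted phenols are known substrates of this coupling. It runs at room temperature and leaves every ether intact.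

Step 14
Reactants: 28 2-(5-ethoxy-3-methoxy-2-{3,5-dimethoxy-4-[3,4,5-trimethoxy-2-(3,4,5-trimethoxyphenoxy)phenoxy]phenoxy}phenoxy)-1,3,5-trimethoxybenzene
Product: 29 2-(3,5-dihydroxy-2-{3,5-dihydroxy-4-[3,4,5-trihydroxy-2-(3,4,5-trihydroxyphenoxy)phenoxy]phenoxy}phenoxy)benzene-1,3,5-triol
Conditions: BBr3 (about 30 equiv), CH2Cl2, −78 °C to rt, Ar; then degassed MeOH/H2O, 0 °C
Reagents that add atoms: none
Why: Lewis-acid ether cleavage; BBr3 coordinates each alkyl aryl ether oxygen and bromide removes the methyl or ethyl group by SN2, whereas the diaryl ethers offer no sp3 carbon and should survive. Hydrolysis of the aryl borates under argon releases the thirteen phenols of the target.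

## Compound list

1 | 2,4,6-trimethoxyphenol | COc1cc(OC)c(O)c(OC)c1 | starting material
2 | chloroacetone (1-chloropropan-2-one) | CC(=O)CCl | starting material
3 | 1-(2,4,6-trimethoxyphenoxy)propan-2-one | CC(=O)COc1c(OC)cc(OC)cc1OC | intermediate
4 | N,N-dimethylformamide dimethyl acetal | COC(OC)N(C)C | starting material
5 | (Z)-4-(dimethylamino)-3-(2,4,6-trimethoxyphenoxy)but-3-en-2-one | CC(=O)/C(Oc1c(OC)cc(OC)cc1OC)=C/N(C)C | intermediate
6 | (E)-4-hydroxy-3-(2,4,6-trimethoxyphenoxy)but-3-en-2-one (chelated enol of 3-oxo-2-(2,4,6-trimethoxyphenoxy)butanal) | CC(=O)/C(Oc1c(OC)cc(OC)cc1OC)=C\O | intermediate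
7 | benzyl bromide | BrCc1ccccc1 | starting material
8 | (Z)-4-(benzyloxy)-3-(2,4,6-trimethoxyphenoxy)but-3-en-2-one | CC(=O)/C(Oc1c(OC)cc(OC)cc1OC)=C/OCc1ccccc1 | intermediate
9 | (Z)-6-(benzyloxy)-1,1,1-trifluoro-5-(2,4,6-trimethoxyphenoxy)hex-5-ene-2,4-dione | FC(F)(F)C(=O)CC(=O)/C(Oc1c(OC)cc(OC)cc1OC)=C/OCc1ccccc1 | intermediate (not isolated)
10 | (Z)-4-(benzyloxy)-1-diazo-3-(2,4,6-trimethoxyphenoxy)but-3-en-2-one | [N-]=[N+]=CC(=O)/C(Oc1c(OC)cc(OC)cc1OC)=C/OCc1ccccc1 | intermediate
11 | ethoxyethyne | C#COCC | starting material
12 | (3Z)-4-(benzyloxy)-3-(2,4,6-trimethoxyphenoxy)buta-1,3-dien-1-one | O=C=C/C(Oc1c(OC)cc(OC)cc1OC)=C/OCc1ccccc1 | intermediate (not isolated)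
13 | 4-[(Z)-2-(benzyloxy)-1-(2,4,6-trimethoxyphenoxy)ethenyl]-3-ethoxycyclobut-2-en-1-one (racemic) | CCOC1=CC(=O)C1/C(Oc2c(OC)cc(OC)cc2OC)=C/OCc2ccccc2 | intermediate (not isolated)
14 | (3E,5Z)-6-(benzyloxy)-3-ethoxy-5-(2,4,6-trimethoxyphenoxy)hexa-1,3,5-trien-1-one | O=C=C/C(OCC)=C\C(Oc1c(OC)cc(OC)cc1OC)=C\OCc1ccccc1 | intermediate (not isolated)
15 | 6-(benzyloxy)-3-ethoxy-5-(2,4,6-trimethoxyphenoxy)cyclohexa-2,4-dien-1-one (racemic) | CCOC1=CC(=O)C(OCc2ccccc2)C(Oc2c(OC)cc(OC)cc2OC)=C1 | intermediate (not isolated)
16 | 2-(benzyloxy)-5-ethoxy-3-(2,4,6-trimethoxyphenoxy)phenol | CCOc1cc(O)c(OCc2ccccc2)c(Oc2c(OC)cc(OC)cc2OC)c1 | intermediate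
17 | 2-(benzyloxy)-5-ethoxy-1-methoxy-3-(2,4,6-trimethoxyphenoxy)benzene | CCOc1cc(OC)c(OCc2ccccc2)c(Oc2c(OC)cc(OC)cc2OC)c1 | intermediate
18 | 4-ethoxy-2-methoxy-6-(2,4,6-trimethoxyphenoxy)phenol | CCOc1cc(OC)c(O)c(Oc2c(OC)cc(OC)cc2OC)c1 | intermediate
19 | 2-bromo-3,4,5-trimethoxybenzaldehyde | COc1cc(C=O)c(Br)c(OC)c1OC | starting material
20 | 3,4,5-trimethoxyphenol | COc1cc(O)cc(OC)c1OC | starting material
21 | 3,4,5-trimethoxy-2-(3,4,5-trimethoxyphenoxy)benzaldehyde | COc1cc(C=O)c(Oc2cc(OC)c(OC)c(OC)c2)c(OC)c1OC | intermediate
22 | 3,4,5-trimethoxy-2-(3,4,5-trimethoxyphenoxy)phenyl formate | COc1cc(OC=O)c(Oc2cc(OC)c(OC)c(OC)c2)c(OC)c1OC | intermediate (not isolated)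
23 | 3,4,5-trimethoxy-2-(3,4,5-trimethoxyphenoxy)phenol | COc1cc(O)c(Oc2cc(OC)c(OC)c(OC)c2)c(OC)c1OC | intermediate
24 | 2-iodo-1,3-dimethoxybenzene | COc1cccc(OC)c1I | starting material
25 | 1-(2,6-dimethoxyphenoxy)-3,4,5-trimethoxy-2-(3,4,5-trimethoxyphenoxy)benzene | COc1cc(Oc2c(OC)cccc2OC)c(Oc2cc(OC)c(OC)c(OC)c2)c(OC)c1OC | intermediate
26 | 2-{3,5-dimethoxy-4-[3,4,5-trimethoxy-2-(3,4,5-trimethoxyphenoxy)phenoxy]phenyl}-4,4,5,5-tetramethyl-1,3,2-dioxaborolane | COc1cc(Oc2c(OC)cc(B3OC(C)(C)C(C)(C)O3)cc2OC)c(Oc2cc(OC)c(OC)c(OC)c2)c(OC)c1OC | intermediate (not isolated)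
27 | {3,5-dimethoxy-4-[3,4,5-trimethoxy-2-(3,4,5-trimethoxyphenoxy)phenoxy]phenyl}boronic acid | COc1cc(Oc2c(OC)cc(B(O)O)cc2OC)c(Oc2cc(OC)c(OC)c(OC)c2)c(OC)c1OC | intermediate
28 | 2-(5-ethoxy-3-methoxy-2-{3,5-dimethoxy-4-[3,4,5-trimethoxy-2-(3,4,5-trimethoxyphenoxy)phenoxy]phenoxy}phenoxy)-1,3,5-trimethoxybenzene | COc1cc(OC)c(Oc2cc(OCC)cc(OC)c2Oc2cc(OC)c(Oc3cc(OC)c(OC)c(OC)c3Oc3cc(OC)c(OC)c(OC)c3)c(OC)c2)c(OC)c1 | intermediate
29 | 2-(3,5-dihydroxy-2-{3,5-dihydroxy-4-[3,4,5-trihydroxy-2-(3,4,5-trihydroxyphenoxy)phenoxy]phenoxy}phenoxy)benzene-1,3,5-triol | Oc1cc(O)c(Oc2cc(O)cc(O)c2Oc2cc(O)c(Oc3cc(O)c(O)c(O)c3Oc3cc(O)c(O)c(O)c3)c(O)c2)c(O)c1 | target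

## Step count and least certain steps

Total: 14 steps. Longest linear sequence: 10 steps (steps 1 to 8, then 13 and 14). The ring C–D–E branch (steps 9 to 12) has 4 steps before the convergent step 13.

Step 6 (key step).
- What may go wrong: photochemical isomerization of the enol ether double bond, which would bring the benzyloxy oxygen next to the carbene or ketene carbon and open oxonium ylide pathways. A slow (2+2) capture would let the vinylketene dimerize or acylate the product phenol. The trimethoxyphenoxy chromophore may absorb the light competitively, with secondary photochemistry. The donor-substituted vinylketene has no direct precedent in this reaction.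
- Fallback: ring B is taken from a preformed benzene instead of being built; the route sets out from 1 and 7 and rejoins at 17. Commercial 5-bromovanillin (COc1cc(C=O)cc(Br)c1O) is O-benzylated with 7 (K2CO3, DMF) to give 4-(benzyloxy)-3-bromo-5-methoxybenzaldehyde F1. Coupling of F1 with 1 (CuI, picolinic acid, K3PO4, DMSO, 90 °C) gives 4-(benzyloxy)-3-methoxy-5-(2,4,6-trimethoxyphenoxy)benzaldehyde F2. Baeyer–Villiger oxidation with mCPBA gives 4-(benzyloxy)-3-methoxy-5-(2,4,6-trimethoxyphenoxy)phenyl formate F3, and methanolysis gives 4-(benzyloxy)-3-methoxy-5-(2,4,6-trimethoxyphenoxy)phenol F4. O-Ethylation (EtI, K2CO3) gives 17. The price is a hindered copper coupling for the ether between rings A and B, which the main route avoids.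

Step 13.
- What may go wrong: slow copper-mediated C–O bond formation at the doubly flanked phenol oxygen, so that protodeboronation, oxidative homocoupling and hydroxylation of the boronic acid consume 27.
- Fallback: the coupling is changed from oxidative boron chemistry to an Ullmann reaction of an aryl halide; it sets out from 27 and 18 and rejoins at 28. Base-promoted ipso-iododeboronation of 27 (I2, K2CO3, MeCN, 80 °C), which should spare the electron-rich rings better than an acidic electrophilic iodine source, gives 5-iodo-1,3-dimethoxy-2-[3,4,5-trimethoxy-2-(3,4,5-trimethoxyphenoxy)phenoxy]benzene F5. F5 is an unhindered aryl iodide and is coupled with the hindered phenol 18 (CuI, picolinic acid, K3PO4, DMSO, 90 °C) to give 28.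

Step 11.
- What may go wrong: sluggish activation of the iodide between two methoxy groups and slow C–O bond formation with an ortho-substituted phenoxide, leading to hydrodehalogenation of 24 and incomplete conversion.
- Fallback: the polarity is reversed and the metal changed; it sets out from 23 and rejoins at 25. Phenol 23 is converted with Tf2O and pyridine into 3,4,5-trimethoxy-2-(3,4,5-trimethoxyphenoxy)phenyl trifluoromethanesulfonate F6. F6 is coupled with commercial 2,6-dimethoxyphenol (COc1cccc(OC)c1O) under palladium catalysis (Pd(OAc)2, 2-di-tert-butylphosphino-2',4',6'-triisopropylbiphenyl, K3PO4, toluene, 100 °C) to give 25.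

Step 14.
- What may go wrong: incomplete dealkylation of thirteen ethers, giving mixtures of partially alkylated phenols, and air oxidation of the pyrogallol and para-dioxygenated units during work-up and purification.
- Fallback: the isolation goes through a stable derivative; it sets out from 28 and rejoins at 29. The crude product of the BBr3 cleavage is not exposed to air but acetylated at once (Ac2O, pyridine). This gives 2-(3,5-diacetoxy-2-{3,5-diacetoxy-4-[3,4,5-triacetoxy-2-(3,4,5-triacetoxyphenoxy)phenoxy]phenoxy}phenoxy)benzene-1,3,5-triyl triacetate F7. F7 can be purified on silica and checked for complete dealkylation. Acid-catalysed methanolysis (HCl from AcCl in degassed MeOH, rt, Ar) then gives 29.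

Step 5.
- What may go wrong: conjugate addition–elimination of the amide base or of the enolate at the β-benzyloxy enone (loss of benzyloxide), O- instead of C-trifluoroacetylation, and decomposition of the diazo ketone on acidic supports.
- Fallback: the diazo group is built from a bromomethyl ketone instead of by diazo transfer; it sets out from 8 and rejoins at 10. Soft enolization of 8 (Me3SiOTf, Et3N, CH2Cl2, 0 °C) gives {[(3Z)-4-(benzyloxy)-3-(2,4,6-trimethoxyphenoxy)buta-1,3-dien-2-yl]oxy}trimethylsilane F8. One equivalent of N-bromosuccinimide in THF at −78 °C, kept cold to spare the electron-rich ring A, gives (Z)-4-(benzyloxy)-1-bromo-3-(2,4,6-trimethoxyphenoxy)but-3-en-2-one F9. N,N'-Ditosylhydrazine and DBU in THF at 0 °C then convert F9 into 10.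

## Further compounds

F1 | step 6 | 4-(benzyloxy)-3-bromo-5-methoxybenzaldehyde | COc1cc(C=O)cc(Br)c1OCc1ccccc1
F2 | step 6 | 4-(benzyloxy)-3-methoxy-5-(2,4,6-trimethoxyphenoxy)benzaldehyde | COc1cc(OC)c(Oc2cc(C=O)cc(OC)c2OCc2ccccc2)c(OC)c1
F3 | step 6 | 4-(benzyloxy)-3-methoxy-5-(2,4,6-trimethoxyphenoxy)phenyl formate | COc1cc(OC)c(Oc2cc(OC=O)cc(OC)c2OCc2ccccc2)c(OC)c1
F4 | step 6 | 4-(benzyloxy)-3-methoxy-5-(2,4,6-trimethoxyphenoxy)phenol | COc1cc(OC)c(Oc2cc(O)cc(OC)c2OCc2ccccc2)c(OC)c1
F5 | step 13 | 5-iodo-1,3-dimethoxy-2-[3,4,5-trimethoxy-2-(3,4,5-trimethoxyphenoxy)phenoxy]benzene | COc1cc(Oc2c(OC)cc(I)cc2OC)c(Oc2cc(OC)c(OC)c(OC)c2)c(OC)c1OC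
F6 | step 11 | 3,4,5-trimethoxy-2-(3,4,5-trimethoxyphenoxy)phenyl trifluoromethanesulfonate | COc1cc(OS(=O)(=O)C(F)(F)F)c(Oc2cc(OC)c(OC)c(OC)c2)c(OC)c1OC
F7 | step 14 | 2-(3,5-diacetoxy-2-{3,5-diacetoxy-4-[3,4,5-triacetoxy-2-(3,4,5-triacetoxyphenoxy)phenoxy]phenoxy}phenoxy)benzene-1,3,5-triyl triacetate | CC(=O)Oc1cc(OC(C)=O)c(Oc2cc(OC(C)=O)cc(OC(C)=O)c2Oc2cc(OC(C)=O)c(Oc3cc(OC(C)=O)c(OC(C)=O)c(OC(C)=O)c3Oc3cc(OC(C)=O)c(OC(C)=O)c(OC(C)=O)c3)c(OC(C)=O)c2)c(OC(C)=O)c1
F8 | step 5 | {[(3Z)-4-(benzyloxy)-3-(2,4,6-trimethoxyphenoxy)buta-1,3-dien-2-yl]oxy}trimethylsilane | C=C(O[Si](C)(C)C)/C(Oc1c(OC)cc(OC)cc1OC)=C/OCc1ccccc1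
F9 | step 5 | (Z)-4-(benzyloxy)-1-bromo-3-(2,4,6-trimethoxyphenoxy)but-3-en-2-one | BrCC(=O)/C(Oc1c(OC)cc(OC)cc1OC)=C/OCc1ccccc1
A1 | alternative 1 | 2,6-dimethoxybenzene-1,4-diol | COc1cc(O)cc(OC)c1O
A2 | alternative 1 | 4-fluoro-3-methoxy-5-(2,4,6-trimethoxyphenoxy)benzaldehyde | COc1cc(OC)c(Oc2cc(C=O)cc(OC)c2F)c(OC)c1
A3 | alternative 1 | 4-fluoro-2,6-dimethoxy-3-(3,4,5-trimethoxyphenoxy)benzaldehyde | COc1cc(F)c(Oc2cc(OC)c(OC)c(OC)c2)c(OC)c1C=O
A4 | alternative 1 | 4-{4-[4-formyl-3,5-dimethoxy-2-(3,4,5-trimethoxyphenoxy)phenoxy]-3,5-dimethoxyphenoxy}-3-methoxy-5-(2,4,6-trimethoxyphenoxy)benzaldehyde | COc1cc(OC)c(Oc2cc(C=O)cc(OC)c2Oc2cc(OC)c(Oc3cc(OC)c(C=O)c(OC)c3Oc3cc(OC)c(OC)c(OC)c3)c(OC)c2)c(OC)c1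
A5 | alternative 2 | 3,4-dimethoxycyclobut-3-ene-1,2-dione (dimethyl squarate) | COC1=C(OC)C(=O)C1=O
A6 | alternative 2 | {(Z)-2-[4-(benzyloxy)-2,6-dimethoxyphenoxy]ethenyl}lithium | [Li]/C=C\Oc1c(OC)cc(OCc2ccccc2)cc1OC
A7 | alternative 2 | 4-{(Z)-2-[4-(benzyloxy)-2,6-dimethoxyphenoxy]ethenyl}-2,3,4-trimethoxycyclobut-2-en-1-one (racemic) | COC1=C(OC)C(OC)(/C=C\Oc2c(OC)cc(OCc3ccccc3)cc2OC)C1=O
A8 | alternative 2 | 6-[4-(benzyloxy)-2,6-dimethoxyphenoxy]-2,3,4-trimethoxyphenol | COc1cc(Oc2c(OC)cc(OCc3ccccc3)cc2OC)c(O)c(OC)c1OC
A9 | alternative 3 | methyl 6-[2-(benzyloxy)-3,5-dimethoxyphenoxy]-3,5-dioxohexanoate | COC(=O)CC(=O)CC(=O)COc1cc(OC)cc(OC)c1OCc1ccccc1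
A10 | alternative 3 | 2-[2-(benzyloxy)-3,5-dimethoxyphenoxy]benzene-1,3,5-triol | Oc1cc(O)c(Oc2cc(OC)cc(OC)c2OCc2ccccc2)c(O)c1
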